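**Retrosynthetic overview**

1. Target 14 ⇐ tetrabenzyl ether 13 by Lewis-acid debenzylation; both catechol rings are bought intact (in 4 and 10).
2. 13 ⇐ one-pot union of allylic gem-diboronate 8, methyl glyoxylate 9 and aryl bromide 10: C2–C3 by catalytic asymmetric allylboration, O1–C5 by lactonization (the only ring made in the route), then the exocyclic CH–aryl bond by Suzuki–Miyaura coupling.
3. Enabling feature: in the lactone ring O1–C2–C3–C4–C5 the exocyclic C4=CH alkene makes O1–C2–C3–C4=CH a homoallylic alcohol unit. Its vinyl CH, cis to C3, is exactly where the second boron of an α-boryl allylboronate ends up, and the ester carbon C5 on C4 closes the ring onto O1.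
4. 8 ⇐ Negishi coupling of a diborylmethylzinc reagent (from 6) with (E)-α-bromoacrylate 5 ⇐ Horner–Wadsworth–Emmons olefination of aldehyde 4 with bromophosphonate 3 (from 1).

Key step: step 4

Assumption: the sense of induction of TRIP with methyl glyoxylate is taken to follow the accepted hydrogen-bonded chair model for aldehyde allylboration, which assigns the (S)-catalyst to Si-face attack; if it proves opposite, the (R)-catalyst is used with no other change.

**Step 1**
Reactants: 1 methyl 2-[bis(2,2,2-trifluoroethoxy)phosphoryl]acetate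
Product: 3 methyl 2-bromo-2-[bis(2,2,2-trifluoroethoxy)phosphoryl]acetate, via dibromophosphonate 2 (not isolated)
Conditions: Br2, aq NaOH, 0 °C; crude 2, then SnCl2·2H2O, EtOH–H2O, 0 °C to rt
Reagents that add atoms: bromine, BrBr
Why: Exhaustive electrophilic α-bromination of the doubly activated methylene followed by chemoselective reductive monodebromination with divalent tin is the established way to α-bromophosphonoacetates; 3 is racemic and its stereocentre is destroyed in step 2.

**Step 2**
Reactants: 3 methyl 2-bromo-2-[bis(2,2,2-trifluoroethoxy)phosphoryl]acetate; 4 3,4-bis(benzyloxy)benzaldehyde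
Product: 5 methyl (E)-2-bromo-3-[3,4-bis(benzyloxy)phenyl]prop-2-enoate
Conditions: KOt-Bu, 18-crown-6, THF, −78 °C
Reagents that add atoms: none
Why: Horner–Wadsworth–Emmons olefination with a bis(trifluoroethyl) phosphonate is kinetically controlled (Still–Gennari-type) and should place the aryl group cis to the ester, giving the (E)-bromoacrylate; this geometry is what later becomes the trans relationship of C2 and C3.

**Step 3**
Reactants: 5 methyl (E)-2-bromo-3-[3,4-bis(benzyloxy)phenyl]prop-2-enoate; 6 bis(4,4,5,5-tetramethyl-1,3,2-dioxaborolan-2-yl)methane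
Product: 8 methyl (Z)-2-[bis(4,4,5,5-tetramethyl-1,3,2-dioxaborolan-2-yl)methyl]-3-[3,4-bis(benzyloxy)phenyl]prop-2-enoate, via diborylmethylzinc bromide 7 (not isolated)
Conditions: 6, lithium 2,2,6,6-tetramethylpiperidide, THF, 0 °C; ZnBr2, 0 °C to rt; then 5, Pd(OAc)2 (5 mol%), SPhos (2-dicyclohexylphosphino-2',6'-dimethoxybiphenyl, 10 mol%), THF, 40 °C
Reagents that add atoms: none
Why: Negishi coupling (oxidative addition of zerovalent palladium into the alkenyl C–Br bond, transmetalation from zinc, reductive elimination) should proceed with retention of alkene geometry, the organozinc tolerates the methyl ester, and both boron atoms stay on the new sp3 carbon.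

**Step 4**
Reactants: 8 methyl (Z)-2-[bis(4,4,5,5-tetramethyl-1,3,2-dioxaborolan-2-yl)methyl]-3-[3,4-bis(benzyloxy)phenyl]prop-2-enoate; 9 methyl glyoxylate (freshly distilled); 10 4-bromo-1,2-bis(benzyloxy)benzene
Product: 13 methyl (2S,3S,4E)-4-[3,4-bis(benzyloxy)benzylidene]-3-[3,4-bis(benzyloxy)phenyl]-5-oxooxolane-2-carboxylate, via borate adduct 11 (not isolated), via alkenylboronate lactone 12 (not isolated)
Conditions: 9 (1.3 equiv), (S)-TRIP [(S)-3,3'-bis(2,4,6-triisopropylphenyl)-1,1'-binaphthyl-2,2'-diyl hydrogen phosphate, 10 mol%], 4 Å MS, toluene, −20 °C to rt; then TsOH·H2O (20 mol%), 40 °C; then 10, Pd(OAc)2 (5 mol%), SPhos (10 mol%), K3PO4 (3 equiv), H2O (5 equiv), THF, 40 °C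
Reagents that add atoms: none
Why: The phosphoric acid hydrogen-bonds to a boronate oxygen of 8 and organises a closed six-membered chair transition state with 9 (closest precedent: chiral-phosphoric-acid-catalysed aldehyde allylboration with α-boryl allylboronates, which gives anti δ-boryl homoallylic alcohols), so C2–C3 forms with the absolute configuration at C2 and C3 set by the catalyst (Si face of the aldehyde) and the anti relationship set by the equatorial γ-aryl group, which in 8 is trans to the diborylmethyl carbon. The boron that does not react should sit pseudo-axial to avoid allylic 1,2-strain with the C4 ester and therefore end cis to C3 on the new exocyclic alkene, so the alkene geometry is fixed before any aryl group is attached. Acid then closes the only new ring, the five-membered lactone O1–C2–C3–C4–C5, by 5-exo-trig acyl substitution of the C2 oxygen (released from boron) on the C5 methyl ester, as known for aldehyde adducts of 2-alkoxycarbonyl allylboronates, and the anti adduct gives the trans lactone. Suzuki–Miyaura coupling of the remaining alkenyl–boron bond with 10 (oxidative addition, transmetalation with retention, reductive elimination) then forms the exocyclic CH–aryl bond and joins the second catechol fragment to the lactone with the E geometry retained. The step needs the two boron atoms to be differentiated, which is secured because allylboration consumes exactly one and turns the other into an alkenylboronate that is inert until palladium is added; it also needs the C2 ester and the C2/C3 centres to survive the coupling, which the weak base with little water at 40 °C should secure.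

**Step 5**
Reactants: 13 methyl (2S,3S,4E)-4-[3,4-bis(benzyloxy)benzylidene]-3-[3,4-bis(benzyloxy)phenyl]-5-oxooxolane-2-carboxylate
Product: 14 methyl (2S,3S,4E)-4-(3,4-dihydroxybenzylidene)-3-(3,4-dihydroxyphenyl)-5-oxooxolane-2-carboxylate
Conditions: BCl3 (10 equiv), pentamethylbenzene (12 equiv), CH2Cl2, −78 to −40 °C; then MeOH–H2O
Reagents that add atoms: none
Why: Lewis-acid debenzylation of aryl benzyl ethers with BCl3 and pentamethylbenzene as a non-basic benzyl-cation scavenger runs at −78 °C, where the methyl ester, the lactone, the C2 and C3 stereocentres and the conjugated E alkene (which would not survive hydrogenolysis) should remain untouched.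

**Compound list**

1 | methyl 2-[bis(2,2,2-trifluoroethoxy)phosphoryl]acetate | COC(=O)CP(=O)(OCC(F)(F)F)OCC(F)(F)F | starting material
2 | methyl 2,2-dibromo-2-[bis(2,2,2-trifluoroethoxy)phosphoryl]acetate | COC(=O)C(Br)(Br)P(=O)(OCC(F)(F)F)OCC(F)(F)F | intermediate
3 | methyl 2-bromo-2-[bis(2,2,2-trifluoroethoxy)phosphoryl]acetate (racemic) | COC(=O)C(Br)P(=O)(OCC(F)(F)F)OCC(F)(F)F | intermediate
4 | 3,4-bis(benzyloxy)benzaldehyde | O=Cc1ccc(OCc2ccccc2)c(OCc2ccccc2)c1 | starting material
5 | methyl (E)-2-bromo-3-[3,4-bis(benzyloxy)phenyl]prop-2-enoate (aryl cis to ester) | COC(=O)/C(Br)=C\c1ccc(OCc2ccccc2)c(OCc2ccccc2)c1 | intermediate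
6 | bis(4,4,5,5-tetramethyl-1,3,2-dioxaborolan-2-yl)methane | C(B1OC(C)(C)C(C)(C)O1)B1OC(C)(C)C(C)(C)O1 | starting material
7 | bromo[bis(4,4,5,5-tetramethyl-1,3,2-dioxaborolan-2-yl)methyl]zinc | Br[Zn]C(B1OC(C)(C)C(C)(C)O1)B1OC(C)(C)C(C)(C)O1 | intermediate
8 | methyl (Z)-2-[bis(4,4,5,5-tetramethyl-1,3,2-dioxaborolan-2-yl)methyl]-3-[3,4-bis(benzyloxy)phenyl]prop-2-enoate (aryl cis to ester) | COC(=O)/C(=C\c1ccc(OCc2ccccc2)c(OCc2ccccc2)c1)C(B1OC(C)(C)C(C)(C)O1)B1OC(C)(C)C(C)(C)O1 | intermediate
9 | methyl glyoxylate | COC(=O)C=O | starting material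
10 | 4-bromo-1,2-bis(benzyloxy)benzene | Brc1ccc(OCc2ccccc2)c(OCc2ccccc2)c1 | starting material
11 | dimethyl (2S,3S,4E)-3-[3,4-bis(benzyloxy)phenyl]-2-[(4,4,5,5-tetramethyl-1,3,2-dioxaborolan-2-yl)oxy]-4-[(4,4,5,5-tetramethyl-1,3,2-dioxaborolan-2-yl)methylidene]pentanedioate | COC(=O)[C@@H](OB1OC(C)(C)C(C)(C)O1)[C@@H](c1ccc(OCc2ccccc2)c(OCc2ccccc2)c1)/C(=C\B1OC(C)(C)C(C)(C)O1)C(=O)OC | intermediate
12 | methyl (2S,3S,4E)-3-[3,4-bis(benzyloxy)phenyl]-5-oxo-4-[(4,4,5,5-tetramethyl-1,3,2-dioxaborolan-2-yl)methylidene]oxolane-2-carboxylate | COC(=O)[C@H]1OC(=O)/C(=C/B2OC(C)(C)C(C)(C)O2)[C@@H]1c1ccc(OCc2ccccc2)c(OCc2ccccc2)c1 | intermediate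
13 | methyl (2S,3S,4E)-4-[3,4-bis(benzyloxy)benzylidene]-3-[3,4-bis(benzyloxy)phenyl]-5-oxooxolane-2-carboxylate | COC(=O)[C@H]1OC(=O)/C(=C/c2ccc(OCc3ccccc3)c(OCc3ccccc3)c2)[C@@H]1c1ccc(OCc2ccccc2)c(OCc2ccccc2)c1 | intermediate
14 | methyl (2S,3S,4E)-4-(3,4-dihydroxybenzylidene)-3-(3,4-dihydroxyphenyl)-5-oxooxolane-2-carboxylate | COC(=O)[C@H]1OC(=O)/C(=C/c2ccc(O)c(O)c2)[C@@H]1c1ccc(O)c(O)c1 | target

**Totals**

Total step count: 5. Longest linear sequence: 5 steps (1 → 3 → 5 → 8 → 13 → 14).

**Steps most likely to fail**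

1. Step 4. The hindered, ester-deactivated gem-diboronate may react too slowly in the closed transition state, so that an uncatalysed background pathway erodes enantio- and diastereoselectivity, or the alkenyl boron may be lost by protodeboronation under the basic coupling conditions. The fallback sets out from 5 and 6 and returns at 13. Palladium-catalysed coupling of 5 with 6 under aqueous KOH (Pd[P(t-Bu)3]2, dioxane–H2O, rt), which consumes one boron, should give methyl (Z)-3-[3,4-bis(benzyloxy)phenyl]-2-[(4,4,5,5-tetramethyl-1,3,2-dioxaborolan-2-yl)methyl]prop-2-enoate F1. The less hindered F1 is taken through the same TRIP-catalysed allylboration of 9 and acid lactonization to methyl (2S,3S)-3-[3,4-bis(benzyloxy)phenyl]-4-methylidene-5-oxooxolane-2-carboxylate F2. Heck arylation of the exocyclic methylene of F2 with bromide 10 (Pd(OAc)2, P(o-tol)3, Et3N, DMF, 80 °C) then gives 13.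

2. Step 3. Transmetalation of the bulky diborylmethylzinc may be slow, one boron may be lost by protodeboronation, or the alkene geometry may scramble at the α-palladated acrylate stage. The fallback sets out from 5 and returns at 8. Reductive carbonylation of 5 (CO/H2, Pd(OAc)2, di(1-adamantyl)-n-butylphosphine, N,N,N',N'-tetramethylethylenediamine, toluene, 100 °C) should give methyl (Z)-3-[3,4-bis(benzyloxy)phenyl]-2-formylprop-2-enoate F3. Condensation with 4-methylbenzenesulfonohydrazide (MeOH, rt) gives the N-tosylhydrazone of that aldehyde F4. Treatment of F4 with NaH and bis(pinacolato)diboron in toluene at 90 °C (Bamford–Stevens generation of the alkenyl diazo compound and formal carbene insertion into the B–B bond) gives 8.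

3. Step 2. Kinetic control in the olefination may be incomplete, and any loss of E geometry would be carried through as cis lactone. The fallback sets out from 4 and returns at 5. Ohira–Bestmann homologation (dimethyl (1-diazo-2-oxopropyl)phosphonate, K2CO3, MeOH) gives 1,2-bis(benzyloxy)-4-ethynylbenzene F5. Deprotonation and acylation (n-BuLi, THF, −78 °C; ClCO2Me) gives methyl 3-[3,4-bis(benzyloxy)phenyl]prop-2-ynoate F6. Palladium-catalysed syn-hydrostannation (Bu3SnH, Pd(PPh3)4, THF, rt) places tin on the α-carbon and gives methyl (E)-3-[3,4-bis(benzyloxy)phenyl]-2-(tributylstannyl)prop-2-enoate F7. Bromodestannylation with retention (Br2, CH2Cl2, −78 °C) gives 5.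

**Further compounds**

F1 | step 4 | methyl (Z)-3-[3,4-bis(benzyloxy)phenyl]-2-[(4,4,5,5-tetramethyl-1,3,2-dioxaborolan-2-yl)methyl]prop-2-enoate | COC(=O)/C(=C\c1ccc(OCc2ccccc2)c(OCc2ccccc2)c1)CB1OC(C)(C)C(C)(C)O1
F2 | step 4 | methyl (2S,3S)-3-[3,4-bis(benzyloxy)phenyl]-4-methylidene-5-oxooxolane-2-carboxylate | COC(=O)[C@H]1OC(=O)C(=C)[C@@H]1c1ccc(OCc2ccccc2)c(OCc2ccccc2)c1
F3 | step 3 | methyl (Z)-3-[3,4-bis(benzyloxy)phenyl]-2-formylprop-2-enoate | COC(=O)/C(C=O)=C\c1ccc(OCc2ccccc2)c(OCc2ccccc2)c1
F4 | step 3 | methyl (Z)-3-[3,4-bis(benzyloxy)phenyl]-2-{[2-(4-methylbenzenesulfonyl)hydrazinylidene]methyl}prop-2-enoate | COC(=O)/C(C=NNS(=O)(=O)c1ccc(C)cc1)=C\c1ccc(OCc2ccccc2)c(OCc2ccccc2)c1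
F5 | step 2 | 1,2-bis(benzyloxy)-4-ethynylbenzene | C#Cc1ccc(OCc2ccccc2)c(OCc2ccccc2)c1
F6 | step 2 | methyl 3-[3,4-bis(benzyloxy)phenyl]prop-2-ynoate | COC(=O)C#Cc1ccc(OCc2ccccc2)c(OCc2ccccc2)c1
F7 | step 2 | methyl (E)-3-[3,4-bis(benzyloxy)phenyl]-2-(tributylstannyl)prop-2-enoate | COC(=O)/C(=C\c1ccc(OCc2ccccc2)c(OCc2ccccc2)c1)[Sn](CCCC)(CCCC)CCCC
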